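**Retrosynthetic overview**
- Target ⇒ three ester C–O bonds on methyl shikimate. A 3,4-orthoacetate tells O3, O4 and O5 apart: it blocks the cis-diol while O5 is esterified, then opens to the axial 3-acetate, leaving O4 for the last acylation.
- Methyl shikimate ⇒ C1=C2 by ring-closing metathesis of an unprotected acyclic triol diene. This is the only ring, closed after all three ring stereocentres are in place.
- Triol diene ⇒ C5–C6 (key bond): a dihydroxypentenal plus 2-(methoxycarbonyl)allylindium, a β-ester carbanion (homoenolate equivalent) made from methyl 2-(bromomethyl)acrylate. The aldehyde carbon and the allylic bromide carbon are both electrophiles; chelation sets C5.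
- Dihydroxypentenal ⇒ zinc fragmentation of methyl 5-deoxy-5-iodo-β-D-ribofuranoside in the same pot. C2 and C3 of D-ribose become C4 and C3 of the target.

Assumption: methyl β-D-ribofuranoside, (S)-3-methylpentanoic acid and (R)-2-methylbutanoic acid are bought as single enantiomers; the acyl configurations (2R in the butanoate, 3S in the pentanoate) are read from the target SMILES.

**Step 1**
Reactants: 1 methyl β-D-ribofuranoside
Product: 2 methyl 5-deoxy-5-iodo-β-D-ribofuranoside
Conditions: PPh3, I2, imidazole, THF, reflux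
Reagents that add atoms: iodine, [I][I]
Why: Garegg–Samuelsson (Appel-type) iodination forms and displaces the alkoxyphosphonium ion far faster at the primary 5-OH than at the two secondary hydroxyls, so the 2,3-diol needs no protection and no stereocentre is touched.

**Step 2**
Reactants: 2 methyl 5-deoxy-5-iodo-β-D-ribofuranoside; 3 methyl 2-(bromomethyl)acrylate
Product: 5 methyl (4R,5S,6R)-4,5,6-trihydroxy-2-methylideneoct-7-enoate, via (2R,3R)-2,3-dihydroxypent-4-enal 4 (not isolated)
Conditions: zinc dust, THF/H2O 4:1, sonication, 40 °C; filter; indium powder, 3, rt; NaHCO3 work-up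
Reagents that add atoms: none
Why: Zinc inserts into the C–I bond and the furanoside fragments to aldehyde 4 (Bernet–Vasella reductive fragmentation), and the allylindium from 3, a β-ester carbanion (homoenolate equivalent), then adds in water (Barbier reaction) through a chelate in which indium is held by the free α-hydroxyl, so attack comes from the face opposite the remaining α-substituent and the new centre forms syn (threo) to that hydroxyl, i.e. 4R (C5 of the target), with the minor 4S epimer removed by chromatography.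

**Step 3**
Reactants: 5 methyl (4R,5S,6R)-4,5,6-trihydroxy-2-methylideneoct-7-enoate
Product: 6 methyl shikimate
Conditions: second-generation Hoveyda–Grubbs catalyst (5 mol%), EtOAc (0.01 M), 60 °C
Reagents that add atoms: none
Why: Ring-closing metathesis, in which the catalyst loads on the monosubstituted vinyl group and closes onto the 1,1-disubstituted acrylate, can only give the six-membered ring with the trisubstituted C1=C2 double bond; loss of ethylene drives it, free hydroxyls are tolerated and no stereocentre is involved.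

**Step 4**
Reactants: 6 methyl shikimate; 7 (S)-3-methylpentanoic acid
Product: 10 methyl (3R,4S,5R)-3-acetoxy-4-hydroxy-5-[(3S)-3-methylpentanoyloxy]cyclohex-1-ene-1-carboxylate, via 3,4-orthoacetate 8 (not isolated), via 5-O-acylated 3,4-orthoacetate 9 (not isolated)
Conditions: MeC(OMe)3 (1.2 equiv), CSA (cat.), MeCN, rt; Et3N, evaporate; 7, DIC, DMAP (1.5 equiv), CH2Cl2, 0 °C to rt; AcOH/H2O 4:1, rt
Reagents that add atoms: trimethyl orthoacetate, CC(OC)(OC)OC; water, O
Why: Only the cis-3,4-diol can form the five-membered cyclic orthoester (acid-catalysed orthoester exchange), the 5-OH is then the only free hydroxyl for a Steglich esterification kept basic by DMAP (the β-stereocentre of 7 cannot epimerise), and mild aqueous acid opens the orthoester so that the acetate stays on the pseudo-axial O3 and the equatorial 4-OH is freed (King–Allbutt orthoester opening), with all ring stereocentres untouched.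

**Step 5**
Reactants: 10 methyl (3R,4S,5R)-3-acetoxy-4-hydroxy-5-[(3S)-3-methylpentanoyloxy]cyclohex-1-ene-1-carboxylate; 11 (R)-2-methylbutanoic acid
Product: 12 methyl (3R,4S,5R)-3-acetoxy-4-[(2R)-2-methylbutanoyloxy]-5-[(3S)-3-methylpentanoyloxy]cyclohex-1-ene-1-carboxylate (CNP0188172.1)
Conditions: 11, DIC, DMAP (cat.), CH2Cl2, 0 °C to rt
Reagents that add atoms: none
Why: Steglich esterification of the last free hydroxyl goes through the acylpyridinium from 11 without forming an alkoxide, so acetyl migration from O3 is not triggered, and because no acid chloride or ketene is involved the α-stereocentre of 11 is retained.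

**Compound list**
1 | methyl β-D-ribofuranoside | CO[C@@H]1O[C@H](CO)[C@@H](O)[C@H]1O | starting material
2 | methyl 5-deoxy-5-iodo-β-D-ribofuranoside | CO[C@@H]1O[C@H](CI)[C@@H](O)[C@H]1O | intermediate
3 | methyl 2-(bromomethyl)acrylate | C=C(CBr)C(=O)OC | starting material
4 | (2R,3R)-2,3-dihydroxypent-4-enal | C=C[C@@H](O)[C@@H](O)C=O | intermediate
5 | methyl (4R,5S,6R)-4,5,6-trihydroxy-2-methylideneoct-7-enoate | C=C[C@@H](O)[C@@H](O)[C@H](O)CC(=C)C(=O)OC | intermediate
6 | methyl shikimate, methyl (3R,4S,5R)-3,4,5-trihydroxycyclohex-1-ene-1-carboxylate | COC(=O)C1=C[C@@H](O)[C@@H](O)[C@H](O)C1 | intermediate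
7 | (S)-3-methylpentanoic acid | CC[C@H](C)CC(=O)O | starting material
8 | methyl 3,4-O-(1-methoxyethylidene)shikimate (both epimers at the orthoester carbon) | COC(=O)C1=C[C@H]2OC(C)(OC)O[C@H]2[C@H](O)C1 | intermediate
9 | methyl 3,4-O-(1-methoxyethylidene)-5-O-[(3S)-3-methylpentanoyl]shikimate | COC(=O)C1=C[C@H]2OC(C)(OC)O[C@H]2[C@H](OC(=O)C[C@@H](C)CC)C1 | intermediate
10 | methyl (3R,4S,5R)-3-acetoxy-4-hydroxy-5-[(3S)-3-methylpentanoyloxy]cyclohex-1-ene-1-carboxylate | COC(=O)C1=C[C@@H](OC(C)=O)[C@@H](O)[C@H](OC(=O)C[C@@H](C)CC)C1 | intermediate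
11 | (R)-2-methylbutanoic acid | CC[C@@H](C)C(=O)O | starting material
12 | methyl (3R,4S,5R)-3-acetoxy-4-[(2R)-2-methylbutanoyloxy]-5-[(3S)-3-methylpentanoyloxy]cyclohex-1-ene-1-carboxylate | CC[C@H](C)CC(=O)O[C@@H]1CC(C(=O)OC)=C[C@@H](OC(C)=O)[C@H]1OC(=O)[C@H](C)CC | target

**Step count and risks**
Total step count: 5. Longest linear sequence: 5 steps (1 → 2 → 5 → 6 → 10 → 12).

The three steps most likely to fail are steps 2, 3 and 4.

Step 2 may give a poor syn:anti ratio on the free dihydroxy aldehyde, or the γ-hydroxy ester may lactonise. The fallback sets out from 2 and comes back at 5; it sets the carbinol by substrate control followed by inversion instead of by chelation. Compound 2 is protected with 2,2-dimethoxypropane and TsOH in acetone as methyl 5-deoxy-5-iodo-2,3-O-isopropylidene-β-D-ribofuranoside F1. Zinc dust with 3 in THF/H2O under sonication then fragments it and adds the allyl unit under Felkin–Anh control to give the anti alcohol methyl (4S)-4-[(4S,5R)-2,2-dimethyl-5-vinyl-1,3-dioxolan-4-yl]-4-hydroxy-2-methylidenebutanoate F2. A Mitsunobu reaction (PPh3, DIAD, 4-nitrobenzoic acid, THF) inverts the carbinol to methyl (4R)-4-[(4S,5R)-2,2-dimethyl-5-vinyl-1,3-dioxolan-4-yl]-2-methylidene-4-(4-nitrobenzoyloxy)butanoate F3. K2CO3 in MeOH at 0 °C frees the syn alcohol methyl (4R)-4-[(4S,5R)-2,2-dimethyl-5-vinyl-1,3-dioxolan-4-yl]-4-hydroxy-2-methylidenebutanoate F4, and AcOH/H2O 4:1 at 40 °C removes the acetonide to give 5.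

Step 3 may suffer from ruthenium hydride isomerisation of the free allylic alcohol to a ketone, catalyst chelation by the triol, or poor solubility. The fallback sets out from 5 and comes back at 6; it masks the hydroxyls before ring closure. Ac2O, pyridine and DMAP give methyl (4R,5S,6R)-4,5,6-triacetoxy-2-methylideneoct-7-enoate F5. Ring-closing metathesis with second-generation Grubbs catalyst in refluxing CH2Cl2 gives methyl 3,4,5-tri-O-acetylshikimate F6, and catalytic NaOMe in MeOH at 0 °C returns 6.

Step 4 may fail if the orthoester opens with the wrong regiochemistry or does not survive the esterification. The fallback sets out from 6 and comes back at 10; it replaces the orthoester by an acetonide and a kinetic acetylation. 2,2-Dimethoxypropane and CSA give methyl 3,4-O-isopropylidene-shikimate F7. Esterification with 7 (DIC, DMAP, CH2Cl2) gives methyl 3,4-O-isopropylidene-5-O-[(3S)-3-methylpentanoyl]shikimate F8, and TFA/H2O in CH2Cl2 at 0 °C gives the diol methyl 5-O-[(3S)-3-methylpentanoyl]shikimate F9. Acetyl chloride (1.05 equiv) with 2,4,6-collidine in CH2Cl2 at −78 °C then acetylates the allylic 3-OH in preference to the 4-OH, which is flanked on both sides, to give 10.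

**Further compounds**
F1 | step 2 | methyl 5-deoxy-5-iodo-2,3-O-isopropylidene-β-D-ribofuranoside | CO[C@@H]1O[C@H](CI)[C@H]2OC(C)(C)O[C@@H]12
F2 | step 2 | methyl (4S)-4-[(4S,5R)-2,2-dimethyl-5-vinyl-1,3-dioxolan-4-yl]-4-hydroxy-2-methylidenebutanoate | C=C[C@H]1OC(C)(C)O[C@H]1[C@@H](O)CC(=C)C(=O)OC
F3 | step 2 | methyl (4R)-4-[(4S,5R)-2,2-dimethyl-5-vinyl-1,3-dioxolan-4-yl]-2-methylidene-4-(4-nitrobenzoyloxy)butanoate | C=C[C@H]1OC(C)(C)O[C@H]1[C@H](OC(=O)c1ccc(cc1)[N+](=O)[O-])CC(=C)C(=O)OC
F4 | step 2 | methyl (4R)-4-[(4S,5R)-2,2-dimethyl-5-vinyl-1,3-dioxolan-4-yl]-4-hydroxy-2-methylidenebutanoate | C=C[C@H]1OC(C)(C)O[C@H]1[C@H](O)CC(=C)C(=O)OC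
F5 | step 3 | methyl (4R,5S,6R)-4,5,6-triacetoxy-2-methylideneoct-7-enoate | C=C[C@@H](OC(C)=O)[C@@H](OC(C)=O)[C@H](OC(C)=O)CC(=C)C(=O)OC
F6 | step 3 | methyl 3,4,5-tri-O-acetylshikimate | COC(=O)C1=C[C@@H](OC(C)=O)[C@@H](OC(C)=O)[C@H](OC(C)=O)C1
F7 | step 4 | methyl 3,4-O-isopropylidene-shikimate | COC(=O)C1=C[C@H]2OC(C)(C)O[C@H]2[C@H](O)C1
F8 | step 4 | methyl 3,4-O-isopropylidene-5-O-[(3S)-3-methylpentanoyl]shikimate | COC(=O)C1=C[C@H]2OC(C)(C)O[C@H]2[C@H](OC(=O)C[C@@H](C)CC)C1
F9 | step 4 | methyl 5-O-[(3S)-3-methylpentanoyl]shikimate | COC(=O)C1=C[C@@H](O)[C@@H](O)[C@H](OC(=O)C[C@@H](C)CC)C1
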